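**Retrosynthetic overview**

- Ring C is opened at O1–C2. This leads back to the o-hydroxyaryl ketone 19, which carries C2 as a dimethyl acetal and C3 with ring B already attached.
- Ring A has para oxygens at C8a and C6, methoxy at C7 next to C6, and the C4 carbon on C4a next to C8a. This is the pattern of a 2-methoxy-5-alkyl-1,4-benzoquinone (16), which a thermal ring expansion of the 4-alkynyl-4-hydroxy-3-methoxycyclobutenone 14 delivers with formation of C8a–C4a.
- 14 comes from the lithium acetylide of alkyne 9 and 3-methoxycyclobutenedione 12, which is made from dimethyl squarate.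
- 9 comes from 2,4,5-trimethoxyphenylacetic acid by formylation, acetalisation, reduction to the aldehyde, ethynyl Grignard addition and silylation.
- Ring order: ring B is bought, ring A is formed in step 10, ring C in step 13.

Key step: step 10

Remark: the target has no stereocentre. The stereocentres of intermediates 5–20 are not controlled and are all erased by step 13, so these compounds are carried as racemic diastereomer mixtures.

**Route**

Step 1
Reactants: 1 2,4,5-trimethoxyphenylacetic acid
Product: 2 methyl 2,4,5-trimethoxyphenylacetate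
Conditions: MeOH, H2SO4 (cat.), reflux
Reagents that add atoms: methanol, CO
Why: Fischer esterification, driven by the excess of methanol, gives the ester needed for the Claisen formylation.

Step 2
Reactants: 2 methyl 2,4,5-trimethoxyphenylacetate; 3 methyl formate
Product: 4 methyl 3-hydroxy-2-(2,4,5-trimethoxyphenyl)prop-2-enoate (enol form of the α-formyl ester)
Conditions: NaH (2 equiv), HCO2Me (excess), THF, 0 °C to rt; then 1 M HCl
Reagents that add atoms: none
Why: Crossed Claisen condensation with the non-enolisable formate is pulled forward by deprotonation of the product to its stabilised sodium enolate, and acidification gives the hydrogen-bonded enol.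

Step 3
Reactants: 4 methyl 3-hydroxy-2-(2,4,5-trimethoxyphenyl)prop-2-enoate
Product: 5 methyl 3,3-dimethoxy-2-(2,4,5-trimethoxyphenyl)propanoate
Conditions: HC(OMe)3, MeOH, TsOH·H2O (cat.), rt; Et3N quench
Reagents that add atoms: trimethyl orthoformate, COC(OC)OC; methanol, CO
Why: Acid-catalysed acetalisation of the formyl tautomer with the orthoformate as water scavenger, kept at room temperature and quenched with base so that the acetal should not lose methanol to the β-methoxyacrylate.

Step 4
Reactants: 5 methyl 3,3-dimethoxy-2-(2,4,5-trimethoxyphenyl)propanoate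
Product: 6 3,3-dimethoxy-2-(2,4,5-trimethoxyphenyl)propanal
Conditions: i-Bu2AlH (1.1 equiv), CH2Cl2, −78 °C; MeOH, then aq potassium sodium tartrate (KNaC4H4O6); crude product used at once
Reagents that add atoms: none
Why: Partial ester reduction, in which the tetrahedral aluminium hemiacetal is held at −78 °C by chelation to a β-methoxy oxygen and releases the aldehyde only in the neutral work-up, which avoids β-elimination of methanol.

Step 5
Reactants: 6 3,3-dimethoxy-2-(2,4,5-trimethoxyphenyl)propanal; 7 ethynylmagnesium bromide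
Product: 8 5,5-dimethoxy-4-(2,4,5-trimethoxyphenyl)pent-1-yn-3-ol (diastereomer mixture)
Conditions: THF, −78 to −20 °C; aq NH4Cl
Reagents that add atoms: none
Why: Grignard 1,2-addition of the weakly basic alkynyl nucleophile should outrun enolisation at low temperature; the new carbinol centre forms without control, which is acceptable because it becomes the C4 ketone in step 12.

Step 6
Reactants: 8 5,5-dimethoxy-4-(2,4,5-trimethoxyphenyl)pent-1-yn-3-ol
Product: 9 triethyl{[5,5-dimethoxy-4-(2,4,5-trimethoxyphenyl)pent-1-yn-3-yl]oxy}silane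
Conditions: Et3SiCl, imidazole, DMAP (cat.), CH2Cl2, 0 °C to rt
Reagents that add atoms: chlorotriethylsilane, CC[Si](Cl)(CC)CC
Why: Imidazole-mediated silylation leaves the acetal alone, and the triethylsilyl ether withstands n-BuLi and 110 °C yet is later cleaved by mild acid in methanol, conditions harmless to the quinone and the acetal.

Step 7
Reactants: 10 dimethyl squarate
Product: 11 4-hydroxy-2,3-dimethoxycyclobut-2-en-1-one
Conditions: LiAlH(OtBu)3 (1.0 equiv), THF, −78 to 0 °C; aqueous work-up
Reagents that add atoms: none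
Why: 1,2-Hydride addition of the bulky, mild alkoxyaluminium hydride to one of the two equivalent squarate carbonyls stops at the mono-alkoxide, which is no longer electrophilic enough for a second reduction.

Step 8
Reactants: 11 4-hydroxy-2,3-dimethoxycyclobut-2-en-1-one
Product: 12 3-methoxycyclobut-3-ene-1,2-dione
Conditions: conc. HCl (cat.), CH2Cl2, rt; used promptly
Reagents that add atoms: none
Why: Acid-catalysed allylic transposition: ionisation of the allylic hydroxyl gives a methoxy-stabilised cyclobutenyl cation, which takes up water at the methoxy-bearing terminus next to the carbonyl and expels methanol to unveil the 1,2-dione (the usual semisquarate preparation).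

Step 9
Reactants: 9 triethyl{[5,5-dimethoxy-4-(2,4,5-trimethoxyphenyl)pent-1-yn-3-yl]oxy}silane; 12 3-methoxycyclobut-3-ene-1,2-dione
Product: 14 4-[5,5-dimethoxy-3-(triethylsilyloxy)-4-(2,4,5-trimethoxyphenyl)pent-1-yn-1-yl]-4-hydroxy-3-methoxycyclobut-2-en-1-one (diastereomer mixture), via lithium acetylide 13 (not isolated)
Conditions: n-BuLi (1.0 equiv), THF, −78 °C; cannulation into 12 in THF, −78 °C; aq NH4Cl at −78 °C
Reagents that add atoms: none
Why: Alkyne deprotonation followed by 1,2-addition of the hard lithium acetylide to the more electrophilic carbonyl, the one next to the methoxy-bearing carbon, since the other carbonyl is deactivated as a vinylogous ester; inverse addition at −78 °C limits double and conjugate addition, and the new carbinol centre needs no control.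

Step 10
Reactants: 14 4-[5,5-dimethoxy-3-(triethylsilyloxy)-4-(2,4,5-trimethoxyphenyl)pent-1-yn-1-yl]-4-hydroxy-3-methoxycyclobut-2-en-1-one
Product: 16 2-[3,3-dimethoxy-1-(triethylsilyloxy)-2-(2,4,5-trimethoxyphenyl)propyl]-5-methoxycyclohexa-2,5-diene-1,4-dione (diastereomer mixture), via alkynyl vinylketene 15 (not isolated)
Conditions: degassed toluene (dilute), 110 °C
Reagents that add atoms: none
Why: Heating opens the cyclobutenone by conrotatory four-electron cleavage of the bond between the carbonyl and the carbinol carbon, and the donor hydroxyl rotates outward, so the alkynyl group of vinylketene 15 lies cis to the ketene. The ketene carbon then bonds to the distal alkyne carbon, closing ring A as a six-membered ring (future C8a–C4a bond) in a Moore cyclisation of an enyne-ketene; the closest known reaction is the thermal rearrangement of 4-alkynyl-4-hydroxycyclobutenones to 1,4-benzoquinones. The ring-closed diradical is quenched by transfer of the hydroxyl hydrogen to the neighbouring ring carbon, which should give quinone 16 directly. No stereocentre is formed and the two in the side chain are spectators. The step needs six- and not five-membered closure, which the sp3 (not radical-stabilising) carbon on the alkyne terminus secures, and it needs outward rotation of the hydroxyl, which the free OH as the strongest donor on that carbon secures. The connectivity of 14 places methoxy next to the carbinol-derived carbonyl and the side chain next to the ketene-derived carbonyl, which fixes OMe at C7, oxygen at C6 and C8a, and the chain at C4a.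

Step 11
Reactants: 16 2-[3,3-dimethoxy-1-(triethylsilyloxy)-2-(2,4,5-trimethoxyphenyl)propyl]-5-methoxycyclohexa-2,5-diene-1,4-dione
Product: 17 2-[1-hydroxy-3,3-dimethoxy-2-(2,4,5-trimethoxyphenyl)propyl]-5-methoxycyclohexa-2,5-diene-1,4-dione
Conditions: PPTS (0.2 equiv), MeOH, rt
Reagents that add atoms: none
Why: Acid-catalysed methanolysis of the triethylsilyl ether, which avoids fluoride on the quinone; in methanol any exchange at the dimethyl acetal or at the methoxyquinone is degenerate.

Step 12
Reactants: 17 2-[1-hydroxy-3,3-dimethoxy-2-(2,4,5-trimethoxyphenyl)propyl]-5-methoxycyclohexa-2,5-diene-1,4-dione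
Product: 19 1-(2,5-dihydroxy-4-methoxyphenyl)-3,3-dimethoxy-2-(2,4,5-trimethoxyphenyl)propan-1-one, via acylquinone 18 (not isolated)
Conditions: Dess–Martin periodinane (1.3 equiv), CH2Cl2, 0 °C to rt; then EtOAc, aq Na2S2O4, rt, under Ar
Reagents that add atoms: none
Why: Dess–Martin oxidation of the secondary carbinol is done while ring A is a quinone and therefore inert to the oxidant, and the electrophilic acylquinone is not stored but reduced at once by dithionite to the hydrogen-bonded o-hydroxyaryl ketone.

Step 13
Reactants: 19 1-(2,5-dihydroxy-4-methoxyphenyl)-3,3-dimethoxy-2-(2,4,5-trimethoxyphenyl)propan-1-one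
Product: 21 6-hydroxy-7-methoxy-3-(2,4,5-trimethoxyphenyl)-4H-chromen-4-one (target), via 2-methoxychromanone 20 (not isolated)
Conditions: TsOH·H2O (10 mol %), toluene, 80 °C, under Ar
Reagents that add atoms: none
Why: Acid-catalysed acetal ionisation and 6-exo-trig attack of the C8a hydroxyl on the oxocarbenium carbon (O1–C2 bond), then elimination of the second methanol across C2–C3, as in the classical isoflavone closure of formylated deoxybenzoins; the C6 hydroxyl is para to C8a–O and cannot reach C2, so it stays free.

**Compound list**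

1 | 2,4,5-trimethoxyphenylacetic acid | COc1cc(OC)c(CC(=O)O)cc1OC | starting material
2 | methyl 2,4,5-trimethoxyphenylacetate | COC(=O)Cc1cc(OC)c(OC)cc1OC | intermediate
3 | methyl formate | COC=O | starting material
4 | methyl 3-hydroxy-2-(2,4,5-trimethoxyphenyl)prop-2-enoate (enol form of the α-formyl ester, double-bond geometry not defined) | COC(=O)C(=CO)c1cc(OC)c(OC)cc1OC | intermediate
5 | methyl 3,3-dimethoxy-2-(2,4,5-trimethoxyphenyl)propanoate (racemic) | COC(=O)C(C(OC)OC)c1cc(OC)c(OC)cc1OC | intermediate
6 | 3,3-dimethoxy-2-(2,4,5-trimethoxyphenyl)propanal (racemic) | O=CC(C(OC)OC)c1cc(OC)c(OC)cc1OC | intermediate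
7 | ethynylmagnesium bromide | C#C[Mg]Br | starting material
8 | 5,5-dimethoxy-4-(2,4,5-trimethoxyphenyl)pent-1-yn-3-ol (diastereomer mixture) | C#CC(O)C(C(OC)OC)c1cc(OC)c(OC)cc1OC | intermediate
9 | triethyl{[5,5-dimethoxy-4-(2,4,5-trimethoxyphenyl)pent-1-yn-3-yl]oxy}silane (diastereomer mixture) | C#CC(O[Si](CC)(CC)CC)C(C(OC)OC)c1cc(OC)c(OC)cc1OC | intermediate
10 | dimethyl squarate (3,4-dimethoxycyclobut-3-ene-1,2-dione) | COC1=C(OC)C(=O)C1=O | starting material
11 | 4-hydroxy-2,3-dimethoxycyclobut-2-en-1-one (racemic) | COC1=C(OC)C(O)C1=O | intermediate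
12 | 3-methoxycyclobut-3-ene-1,2-dione | COC1=CC(=O)C1=O | intermediate
13 | lithium acetylide of 9 | [Li]C#CC(O[Si](CC)(CC)CC)C(C(OC)OC)c1cc(OC)c(OC)cc1OC | intermediate
14 | 4-[5,5-dimethoxy-3-(triethylsilyloxy)-4-(2,4,5-trimethoxyphenyl)pent-1-yn-1-yl]-4-hydroxy-3-methoxycyclobut-2-en-1-one (diastereomer mixture) | COC1=CC(=O)C1(O)C#CC(O[Si](CC)(CC)CC)C(C(OC)OC)c1cc(OC)c(OC)cc1OC | intermediate
15 | alkynyl vinylketene from ring opening of 14 (hydroxyl trans to the ketenyl group) | O=C=C/C(OC)=C(/O)C#CC(O[Si](CC)(CC)CC)C(C(OC)OC)c1cc(OC)c(OC)cc1OC | intermediate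
16 | 2-[3,3-dimethoxy-1-(triethylsilyloxy)-2-(2,4,5-trimethoxyphenyl)propyl]-5-methoxycyclohexa-2,5-diene-1,4-dione (diastereomer mixture) | COC1=CC(=O)C(C(O[Si](CC)(CC)CC)C(C(OC)OC)c2cc(OC)c(OC)cc2OC)=CC1=O | intermediate
17 | 2-[1-hydroxy-3,3-dimethoxy-2-(2,4,5-trimethoxyphenyl)propyl]-5-methoxycyclohexa-2,5-diene-1,4-dione (diastereomer mixture) | COC1=CC(=O)C(C(O)C(C(OC)OC)c2cc(OC)c(OC)cc2OC)=CC1=O | intermediate
18 | 2-[3,3-dimethoxy-2-(2,4,5-trimethoxyphenyl)propanoyl]-5-methoxycyclohexa-2,5-diene-1,4-dione (racemic) | COC1=CC(=O)C(C(=O)C(C(OC)OC)c2cc(OC)c(OC)cc2OC)=CC1=O | intermediate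
19 | 1-(2,5-dihydroxy-4-methoxyphenyl)-3,3-dimethoxy-2-(2,4,5-trimethoxyphenyl)propan-1-one (racemic) | COc1cc(O)c(C(=O)C(C(OC)OC)c2cc(OC)c(OC)cc2OC)cc1O | intermediate
20 | 6-hydroxy-2,7-dimethoxy-3-(2,4,5-trimethoxyphenyl)chroman-4-one (diastereomer mixture) | COC1Oc2cc(OC)c(O)cc2C(=O)C1c1cc(OC)c(OC)cc1OC | intermediate
21 | 6-hydroxy-7-methoxy-3-(2,4,5-trimethoxyphenyl)-4H-chromen-4-one | COc1cc2occ(-c3cc(OC)c(OC)cc3OC)c(=O)c2cc1O | target

**Step count**

Total: 13 steps. Longest linear sequence: 11 steps (steps 1–6 and 9–13); steps 7–8 form the two-step side branch to 12.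

**Steps most likely to fail**

1. Step 10. The ring-closed diradical may be diverted, by five-membered closure or by hydrogen abstraction from the acetal C–H of the side chain in place of hydroxyl-hydrogen transfer, or the substrate may decompose thermally before ring opening. The fallback replaces the diradical pathway by the closed-shell alkenyl variant of the same ring expansion and sets out from 9.
   - Hydrozirconation of 9 with Cp2Zr(H)Cl and iodination with I2 would give triethyl{[(1E)-1-iodo-5,5-dimethoxy-4-(2,4,5-trimethoxyphenyl)pent-1-en-3-yl]oxy}silane F1.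
   - Iodine–lithium exchange with t-BuLi (2 equiv, Et2O, −78 °C) and addition to 12 would give 4-[(1E)-5,5-dimethoxy-3-(triethylsilyloxy)-4-(2,4,5-trimethoxyphenyl)pent-1-en-1-yl]-4-hydroxy-3-methoxycyclobut-2-en-1-one F2.
   - Heating F2 in toluene at 110 °C should open it to a dienylketene, which undergoes 6π-electrocyclisation and enolisation to 2-[3,3-dimethoxy-1-(triethylsilyloxy)-2-(2,4,5-trimethoxyphenyl)propyl]-5-methoxybenzene-1,4-diol F3.
   - Oxidation of F3 with Ag2O in Et2O comes back to the route at 16.

2. Step 12. The acylquinone may be consumed before it is reduced, through addition of the electron-rich trimethoxyphenyl ring or of the enol of the new ketone to the strongly electrophilic quinone. The fallback oxidises the carbinol with ring A masked as a protected hydroquinone and sets out from 16.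
   - Reduction of 16 with aq Na2S2O4 gives 2-[3,3-dimethoxy-1-(triethylsilyloxy)-2-(2,4,5-trimethoxyphenyl)propyl]-5-methoxybenzene-1,4-diol F3, the same compound as in the fallback above.
   - Chloromethyl methyl ether and i-Pr2NEt in CH2Cl2 would give triethyl{1-[4-methoxy-2,5-bis(methoxymethoxy)phenyl]-3,3-dimethoxy-2-(2,4,5-trimethoxyphenyl)propoxy}silane F4.
   - Bu4NF in THF, which is now harmless, would give 1-[4-methoxy-2,5-bis(methoxymethoxy)phenyl]-3,3-dimethoxy-2-(2,4,5-trimethoxyphenyl)propan-1-ol F5.
   - Dess–Martin oxidation would give 1-[4-methoxy-2,5-bis(methoxymethoxy)phenyl]-3,3-dimethoxy-2-(2,4,5-trimethoxyphenyl)propan-1-one F6.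
   - HCl in MeOH at 50 °C removes both methoxymethyl groups and closes ring C in the same operation, which comes back to the route at the target 21.

3. Step 5. Deprotonation of the α-aryl aldehyde by the Grignard reagent and E1cB loss of methoxide, or the same elimination while 6 is handled, may compete with addition. The fallback never frees the aldehyde and sets out from 5.
   - Me(MeO)NH·HCl and AlMe3 in CH2Cl2 would give N-methoxy-N-methyl-3,3-dimethoxy-2-(2,4,5-trimethoxyphenyl)propanamide F7.
   - Addition of ethynylmagnesium bromide 7 (THF, 0 °C) gives a chelated tetrahedral adduct that releases the ketone only on quench, leading to 5,5-dimethoxy-4-(2,4,5-trimethoxyphenyl)pent-1-yn-3-one F8.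
   - 1,2-Reduction with NaBH4 and CeCl3·7H2O in MeOH at −78 °C comes back to the route at 8.

**Further compounds**

F1 | step 10 | triethyl{[(1E)-1-iodo-5,5-dimethoxy-4-(2,4,5-trimethoxyphenyl)pent-1-en-3-yl]oxy}silane | I/C=C/C(O[Si](CC)(CC)CC)C(C(OC)OC)c1cc(OC)c(OC)cc1OC
F2 | step 10 | 4-[(1E)-5,5-dimethoxy-3-(triethylsilyloxy)-4-(2,4,5-trimethoxyphenyl)pent-1-en-1-yl]-4-hydroxy-3-methoxycyclobut-2-en-1-one | COC1=CC(=O)C1(O)/C=C/C(O[Si](CC)(CC)CC)C(C(OC)OC)c1cc(OC)c(OC)cc1OC
F3 | step 10 | 2-[3,3-dimethoxy-1-(triethylsilyloxy)-2-(2,4,5-trimethoxyphenyl)propyl]-5-methoxybenzene-1,4-diol | COc1cc(O)c(C(O[Si](CC)(CC)CC)C(C(OC)OC)c2cc(OC)c(OC)cc2OC)cc1O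
F4 | step 12 | triethyl{1-[4-methoxy-2,5-bis(methoxymethoxy)phenyl]-3,3-dimethoxy-2-(2,4,5-trimethoxyphenyl)propoxy}silane | COCOc1cc(OC)c(OCOC)cc1C(O[Si](CC)(CC)CC)C(C(OC)OC)c1cc(OC)c(OC)cc1OC
F5 | step 12 | 1-[4-methoxy-2,5-bis(methoxymethoxy)phenyl]-3,3-dimethoxy-2-(2,4,5-trimethoxyphenyl)propan-1-ol | COCOc1cc(OC)c(OCOC)cc1C(O)C(C(OC)OC)c1cc(OC)c(OC)cc1OC
F6 | step 12 | 1-[4-methoxy-2,5-bis(methoxymethoxy)phenyl]-3,3-dimethoxy-2-(2,4,5-trimethoxyphenyl)propan-1-one | COCOc1cc(OC)c(OCOC)cc1C(=O)C(C(OC)OC)c1cc(OC)c(OC)cc1OC
F7 | step 5 | N-methoxy-N-methyl-3,3-dimethoxy-2-(2,4,5-trimethoxyphenyl)propanamide | CON(C)C(=O)C(C(OC)OC)c1cc(OC)c(OC)cc1OC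
F8 | step 5 | 5,5-dimethoxy-4-(2,4,5-trimethoxyphenyl)pent-1-yn-3-one | C#CC(=O)C(C(OC)OC)c1cc(OC)c(OC)cc1OC
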